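The chemist who ran the south and north-east flasks left two sets of readings, and I have to say what three new flasks hold at their end.

common to all: solid substrate 0.050 M
- south: partner 0.038 M; run made earlier
- north-east: partner 0.14 M; run made earlier
- Sunday's: partner 0.200 M; time 8.0 d
- Tuesday's: partner 0.100 M; time 8.0 d
- Wednesday's: partner 0.0500 M; time 8.0 d

| run | time / d | single product / % | solid substrate / % |
|---|---|---|---|
| south | 0.625 | 17.6 | 13.7 |
| south | 1.25 | 18.3 | 16.1 |
| south | 2.50 | 16.3 | 14.4 |
| south | 4.00 | 17.5 | 14.7 |
| south | 8.00 | 18.3 | 15.2 |
| north-east | 0.625 | 40.9 | 2.1 |
| north-east | 1.25 | 40.5 | 0 |
| north-east | 2.50 | 38.2 | 0 |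
| north-east | 4.00 | 39.9 | 0.1 |
| north-east | 8.00 | 38.6 | 0 |

(standard deviation of a reading: 1 percentage point)

- solid substrate is a solid; its amount is given per volume of the solution
- what was read earlier has a scatter of 1 percentage point, one standard deviation
- at the start none of the solid substrate is in solution

- which of these holds the largest part of the solid substrate at the end of Sunday's (single product / bis adduct / other mono adduct / solid substrate)
- which of these holds the largest part of the solid substrate at the end of Tuesday's (single product / bis adduct / other mono adduct / solid substrate)
- which of these holds the largest part of the solid substrate at the end of Wednesday's (single product / bis adduct / other mono adduct / solid substrate)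
- amount of single product at the end of Sunday's, in percent of the solid substrate charged

The south run looks contradictory. It was charged partner worth 76.0 % of the solid substrate, and 15.2 % of that solid still lies there at 8.00 d. Yet single product reads 17.6 % at 0.625 d and 18.3 % at the last reading, within the scatter of 1 percentage point, and far less than the partner charged.

The mean single product of that run, set against the partner charged, gives 23.2 %. I call this the partner's take, the part of the charged partner found bound to substrate. Bis adduct carries two partners, other mono adduct carries one, and neither was read, so this figure is a floor for the south run. I judge that the rest of the partner in the south run went another way before the first reading.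

I assume, without proof, that Sunday's flask keeps the south take, and that gives bound partner worth 92.6 % of the substrate charge. If single product in Sunday's stays near the north-east 38.6 %, where solid reads 0 %, and other mono adduct is small, my estimate for Sunday's is about 27.0 % bis adduct.

The forecast names single product for Sunday's at 41 %, and solid substrate for Tuesday's and Wednesday's, holding “so these are equilibria”.

The flask gives bis adduct for Sunday's at 42.8 %, beside 36.3 % single product. Tuesday's and Wednesday's give single product, at 35.7 % and 22.9 %.

    partner → decomposed reagent (k = 2.46 × 10⁻⁴ s⁻¹)
    starting material + partner → single product (k = 0.00384 M⁻¹ s⁻¹)
    partner + single product → bis adduct (k = 0.00300 M⁻¹ s⁻¹)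
    partner + other mono adduct → bis adduct (k = 0.00336 M⁻¹ s⁻¹)
    starting material + partner → other mono adduct (k = 1.43 × 10⁻⁴ M⁻¹ s⁻¹)
    solid substrate ⇌ starting material, rate k6*(cs6 - [starting material]) while solid is left; crystals form when [starting material] > cs6 (solubility = 32.0 mM, k = 0.00191 s⁻¹)

Sunday's take, counting two partners on each bis adduct, is 30.8 %, above the south figure of 23.2 %. Partner left there is 0 %, with 0.138 M standing as decomposed reagent. For the neighbour charged with 0.080 M of partner, the south take gives bound partner worth 37.1 % of the substrate charge. That flask holds 31.9 % single product, 1.15 % other mono adduct and 10.1 % bis adduct, a take of 33.2 %, with 56.9 % remaining as starting material.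

The numbers in the tables were computed with made-up constants.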